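**Assumptions.** The SMILES is read as the (2R,3S)-trans isomer (C2 aryl and C3 CH2OH on opposite faces). The catalyst antipode in Step 5 is assigned by analogy with closely related 2-(benzyloxy)aryl diazoacetates as I recall that precedent; if the sense is reversed on this substrate, use Rh2(R-PTTL)4 with no other change.

## Retrosynthetic overview

1. The acid comes from a methyl cinnamate, made by Wittig olefination of a C5 aryl aldehyde; the C3 CH2OH comes from reduction of a C3 ester.
2. The trans-2-aryl-3-ester dihydrobenzofuran comes from C3 epimerisation of the cis ester.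
3. The cis ester comes from an enantioselective Rh(II)-carbenoid 1,5 C–H insertion of an aryl diazoacetate, which forms the C2–C3 bond and sets C2.
4. The aryl diazoacetate comes from Pd-catalysed coupling of an aryl iodide with ethyl diazoacetate; the iodide comes from Mitsunobu etherification of 5-iodovanillin with O-TBS-vanillyl alcohol (from vanillin).
5. Ring order: both benzene rings are purchased; the dihydrofuran ring is the only ring formed (Step 5).

## Route

**Step 1**
Reactants: 1 vanillin; 2 tert-butyldimethylsilyl chloride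
Product: 3, 4-[(tert-butyldimethylsilyl)oxy]-3-methoxybenzaldehyde
Conditions: TBSCl, imidazole, DMF, rt
Reagents that add atoms: TBSCl, CC(C)(C)[Si](C)(C)Cl
Why: Standard phenol silylation; the TBS group masks the phenol against O–H insertion and quinone-methide chemistry and is removed by hydroxide in the last step.

**Step 2**
Reactants: 3
Product: 4, {4-[(tert-butyldimethylsilyl)oxy]-3-methoxyphenyl}methanol
Conditions: NaBH4, THF/EtOH, 0 °C, short reaction time
Reagents that add atoms: none
Why: Chemoselective borohydride reduction of the aryl aldehyde; the aryl silyl ether survives brief cold exposure.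

**Step 3**
Reactants: 5, 5-iodovanillin (4-hydroxy-3-iodo-5-methoxybenzaldehyde); 4
Product: 6, 4-({4-[(tert-butyldimethylsilyl)oxy]-3-methoxyphenyl}methoxy)-3-iodo-5-methoxybenzaldehyde
Conditions: PPh3, DIAD, THF, 0 °C → rt
Reagents that add atoms: none (both partners are numbered reactants)
Why: Mitsunobu etherification of an acidic phenol with a primary benzylic alcohol; it avoids the unstable p-silyloxybenzyl halide.

**Step 4**
Reactants: 6; 7 ethyl diazoacetate
Product: 8, ethyl 2-diazo-2-[2-({4-[(tert-butyldimethylsilyl)oxy]-3-methoxyphenyl}methoxy)-5-formyl-3-methoxyphenyl]acetate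
Conditions: 7 (1.5 equiv), Pd(PPh3)4 (5 mol %), Ag2CO3 (0.5 equiv), Et3N (1.3 equiv), toluene, rt
Reagents that add atoms: ethyl diazoacetate, CCOC(=O)C=[N+]=[N-]
Why: Pd-catalysed C–H arylation of an acceptor diazo compound by an aryl iodide with retention of the diazo group; it gives the donor/acceptor diazo ester in one step, and the aldehyde and silyl ether are inert at rt.

**Step 5**
Reactants: 8
Product: 9, ethyl (2R,3S)-2-{4-[(tert-butyldimethylsilyl)oxy]-3-methoxyphenyl}-5-formyl-7-methoxy-2,3-dihydro-1-benzofuran-3-carboxylate (cis)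
Conditions: Rh2(S-PTTL)4 (2 mol %), toluene (0.02 M), −60 °C
Reagents that add atoms: none (loss of N2)
Why: Enantioselective intramolecular Rh(II)-carbenoid 1,5 C–H insertion into the doubly activated ArCH2–O bond closes the dihydrofuran ring; the phthaloyl-tert-leucinate catalyst differentiates the enantiotopic benzylic hydrogens and sets C2 as R (C3 forms cis under kinetic control), with roughly 85–95% ee expected.

**Step 6**
Reactants: 9
Product: 10, ethyl (2R,3R)-2-{4-[(tert-butyldimethylsilyl)oxy]-3-methoxyphenyl}-5-formyl-7-methoxy-2,3-dihydro-1-benzofuran-3-carboxylate (trans)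
Conditions: DBU (2 equiv), dry toluene, rt → 40 °C; then recrystallise
Reagents that add atoms: none
Why: Thermodynamic epimerisation through the C3 ester enolate gives the trans isomer while C2 (not acidic, phenol still silylated) is untouched; anhydrous non-nucleophilic base keeps the TBS group on, and recrystallisation here or at 11 raises the ee to >99%.

**Step 7**
Reactants: 10
Product: 11, [(2R,3S)-2-{4-[(tert-butyldimethylsilyl)oxy]-3-methoxyphenyl}-3-(hydroxymethyl)-7-methoxy-2,3-dihydro-1-benzofuran-5-yl]methanol
Conditions: LiBH4 (3 equiv), THF, 0 °C → rt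
Reagents that add atoms: none
Why: Hydride reduction of both the ester and the aldehyde; C3 is now no longer epimerisable (the descriptor changes from R to S only because CIP priorities change).

**Step 8**
Reactants: 11; 12 methyl (triphenylphosphoranylidene)acetate
Product: 13, methyl (2E)-3-[(2R,3S)-2-{4-[(tert-butyldimethylsilyl)oxy]-3-methoxyphenyl}-3-(hydroxymethyl)-7-methoxy-2,3-dihydro-1-benzofuran-5-yl]prop-2-enoate
Conditions: activated MnO2 (10 equiv), 12 (1.3 equiv), CH2Cl2, rt
Reagents that add atoms: methyl (triphenylphosphoranylidene)acetate, COC(=O)C=P(c1ccccc1)(c1ccccc1)c1ccccc1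
Why: Tandem oxidation–Wittig; MnO2 oxidises only the benzylic alcohol (the C3 CH2OH is unactivated) and the stabilised ylide traps the aldehyde in situ as the (E)-cinnamate.

**Step 9**
Reactants: 13
Product: 14, (2E)-3-[(2R,3S)-2-(4-hydroxy-3-methoxyphenyl)-3-(hydroxymethyl)-7-methoxy-2,3-dihydro-1-benzofuran-5-yl]prop-2-enoic acid (target)
Conditions: LiOH·H2O (5 equiv), THF/MeOH/H2O, rt; then aq. citric acid to pH 3
Reagents that add atoms: hydroxide/water, [Li+].[OH-] (O of the CO2H)
Why: Saponification of the methyl ester with concurrent hydroxide cleavage of the aryl silyl ether; the conditions are mild and non-acidic, so the benzylic ether and both stereocentres are unaffected.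

## Compound list

1 | vanillin | COc1cc(C=O)ccc1O | starting material
2 | tert-butyldimethylsilyl chloride | CC(C)(C)[Si](C)(C)Cl | starting material (reagent)
3 | 4-[(tert-butyldimethylsilyl)oxy]-3-methoxybenzaldehyde | COc1cc(C=O)ccc1O[Si](C)(C)C(C)(C)C | intermediate
4 | {4-[(tert-butyldimethylsilyl)oxy]-3-methoxyphenyl}methanol | COc1cc(CO)ccc1O[Si](C)(C)C(C)(C)C | intermediate
5 | 5-iodovanillin | COc1cc(C=O)cc(I)c1O | starting material
6 | 4-({4-[(TBS)oxy]-3-methoxyphenyl}methoxy)-3-iodo-5-methoxybenzaldehyde | COc1cc(C=O)cc(I)c1OCc1ccc(O[Si](C)(C)C(C)(C)C)c(OC)c1 | intermediate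
7 | ethyl diazoacetate | CCOC(=O)C=[N+]=[N-] | starting material
8 | ethyl 2-diazo-2-[2-({4-[(TBS)oxy]-3-methoxyphenyl}methoxy)-5-formyl-3-methoxyphenyl]acetate | CCOC(=O)C(=[N+]=[N-])c1cc(C=O)cc(OC)c1OCc1ccc(O[Si](C)(C)C(C)(C)C)c(OC)c1 | intermediate
9 | ethyl (2R,3S)-cis-2-{4-[(TBS)oxy]-3-methoxyphenyl}-5-formyl-7-methoxy-2,3-dihydrobenzofuran-3-carboxylate | COc1cc([C@@H]2Oc3c(OC)cc(C=O)cc3[C@@H]2C(=O)OCC)ccc1O[Si](C)(C)C(C)(C)C | intermediate
10 | ethyl (2R,3R)-trans-2-{4-[(TBS)oxy]-3-methoxyphenyl}-5-formyl-7-methoxy-2,3-dihydrobenzofuran-3-carboxylate | COc1cc([C@@H]2Oc3c(OC)cc(C=O)cc3[C@H]2C(=O)OCC)ccc1O[Si](C)(C)C(C)(C)C | intermediate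
11 | [(2R,3S)-2-{4-[(TBS)oxy]-3-methoxyphenyl}-3-(hydroxymethyl)-7-methoxy-2,3-dihydrobenzofuran-5-yl]methanol | COc1cc([C@@H]2Oc3c(OC)cc(CO)cc3[C@H]2CO)ccc1O[Si](C)(C)C(C)(C)C | intermediate
12 | methyl (triphenylphosphoranylidene)acetate | COC(=O)C=P(c1ccccc1)(c1ccccc1)c1ccccc1 | starting material
13 | methyl (2E)-3-[(2R,3S)-2-{4-[(TBS)oxy]-3-methoxyphenyl}-3-(hydroxymethyl)-7-methoxy-2,3-dihydrobenzofuran-5-yl]prop-2-enoate | COc1cc([C@@H]2Oc3c(OC)cc(/C=C/C(=O)OC)cc3[C@H]2CO)ccc1O[Si](C)(C)C(C)(C)C | intermediate
14 | (2E)-3-[(2R,3S)-2-(4-hydroxy-3-methoxyphenyl)-3-(hydroxymethyl)-7-methoxy-2,3-dihydrobenzofuran-5-yl]prop-2-enoic acid | COc1cc([C@@H]2Oc3c(OC)cc(/C=C/C(=O)O)cc3[C@H]2CO)ccc1O | target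

## Summary

**Total steps:** 9.
**Longest linear sequence:** 9 (vanillin → 14); 5-iodovanillin enters at Step 3, 7 steps from the target.

**Three steps most likely to fail, each with a fallback**

1. **Step 5 (Rh C–H insertion).** The ee and cis selectivity are unproven with the 7-OMe/5-CHO pattern and an ethyl ester, and carbonyl-ylide formation with the aldehyde could compete. Fallback: abandon the carbenoid route and make the racemic trans core biomimetically. Ag2O oxidative dimerisation of coniferyl alcohol gives (±)-dehydrodiconiferyl alcohol; MnO2 gives the enal and Pinnick oxidation gives the (±)-acid. Resolve by preparative chiral SFC or a diastereomeric amine salt.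

2. **Step 4 (Pd coupling with ethyl diazoacetate).** The iodide is flanked by a bulky ortho ether and the product is a sensitive diazo compound. Fallback: switch to a Regitz diazo-transfer/Heck strategy. O-alkylate methyl (5-bromo-2-hydroxy-3-methoxyphenyl)acetate with the vanillyl unit and carry out p-ABSA/DBU diazo transfer. After C–H insertion, epimerisation and ester reduction, install the side chain by Heck coupling of the 5-bromide with methyl acrylate.

3. **Step 6 (C3 epimerisation).** If the silyl ether is lost, the free phenoxide could open the ring via a quinone methide and erode ee; DBU may also be sluggish. Fallback: avoid base epimerisation altogether. Use the enantiomeric catalyst so that the insertion sets C3, reduce the cis ester to the cis CH2OH compound, and then equilibrate C2 to the trans isomer by mild acid-catalysed benzylic ring opening and reclosure, with C3 fixed.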